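**Assumption:** the target has no stereocentre and no stereogenic double bond, so "single enantiomer" is read as the one achiral constitution drawn, and no step has to set or protect configuration. Compounds 1, 5 and 7 are taken as commercial.

## Structural features

The target is a 2-(2-arylethyl)chromone: a 4H-chromen-4-one bicycle (pyranone ring O1–C2=C3–C4(=O)–C4a–C8a fused to a benzene ring) carrying methoxy groups at C6 and C7. C2 bears a saturated CH2–CH2 chain that ends at C1' of a 4-hydroxy-3-methoxyphenyl ring, and C3 is unsubstituted. There is no stereocentre, so the problem is one of connectivity and regiochemistry only. The fragile points are the free guaiacol-type phenol (acidic, nucleophilic, easily oxidised) and the vinylogous ester C2=C3 (open to conjugate addition, ring opening by hard nucleophiles and over-reduction). One free phenol must also be kept distinct from three aryl methyl ethers, which rules out a late global demethylation. The real difficulty is the pyranone ring: the C4 carbonyl, the C2 alkyl group and the ring oxygen must be placed with chromone (not aurone or coumarin) regiochemistry on an electron-rich arene. The key step exploits two features of this ring: C4 is an isolated one-carbon carbonyl between aryl carbon C4a and C3, so it can arrive as carbon monoxide, and O1–C2=C3–C4=O is formally a phenol added across an ynone, so C2–C3 with the whole arylethyl chain can arrive as a terminal alkyne. Since O1 and C4a are ortho on the benzo ring, the ring dissects into an ortho-iodophenol, CO and a 4-arylbut-1-yne.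

## Logic of the disconnections

**11 ⇒ 10.** The O–CH2 bond of a methoxymethyl acetal on the guaiacyl oxygen is cut. The free ArOH of 11 would compete as an O-nucleophile for the acyl-palladium intermediate of the key step and would consume base and phosphorylating agent in the alkyne synthesis. The gain is a key step with only one phenol in play. The demand on the forward step is an acetal cleavage mild enough to leave the pyranone and the three aryl methyl ethers alone.

**10 ⇒ 6 + 7 + 4.** Three bonds of the pyranone ring are cut at once: C4a–C4, C4–C3 and O1–C2. In one sentence, the route is a palladium-catalysed carbonylative three-component annulation of 6, 7 and 4 that builds the whole heterocycle. The bicyclic core collapses to a monocyclic iodophenol, a one-carbon unit and a terminal alkyne that already carries the complete arylethyl side chain, and no precursor contains the ring carbonyl. The demands are that insertion of 7 precedes alkynylation, that the acyl-palladium species is captured by the alkyne and not by amine or phenol, and that the ring closes 6-endo at C2 and not 5-exo at C3.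

**4 ⇒ 2 (through 3).** The triple bond is traced back to a methyl ketone: the two π-bonds between the terminal carbons are exchanged for the C=O bond and two C–H bonds, with no change in the carbon skeleton. This ties the alkyne to a cheap C6–C4 building block in which all four chain carbons are in place. The demand is regioselective enolisation at the methyl group and complete elimination of the enol derivative 3.

**2 ⇒ 1.** The same O–CH2 acetal bond is cut. 1 is commercial and carries the correct arene substitution and chain length. The forward step must alkylate the phenol without touching the ketone.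

**6 ⇒ 5.** The C–I bond is cut. 5 is commercial and its substitution pattern directs an electrophile to the one position that becomes C4a. The forward step must mono-iodinate ortho to the hydroxyl and para to a methoxy group without oxidising the ring.

## Other disconnections considered

**Alternative 1:** (the first that comes to mind) cut C2–C3 and O1–C2. A Claisen condensation of the dianion of 1-(2-hydroxy-4,5-dimethoxyphenyl)ethan-1-one A1 with methyl 3-[3-methoxy-4-(methoxymethoxy)phenyl]propanoate A2 would give the β-diketone A3, and acid cyclodehydration of A3 would release the acetal and give 11. This is short and reliable, but it is the default, biosynthesis-like 1,3-diketone logic. Structurally A1 already holds the C4a–C4 bond and the carbonyl, so the ring problem is only half addressed. Mechanistically the cross-Claisen needs excess strong base on a phenoxide-enolate and competes with self-condensation of the enolisable ester A2. The chosen plan instead forms three ring bonds from three simple components in one operation.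

**Alternative 2:** cut the bond between the two chain carbons. A vinylogous aldol condensation of 6,7-dimethoxy-2-methyl-4H-chromen-4-one A4 with 4-hydroxy-3-methoxybenzaldehyde A5 would give the styrylchromone A6, and hydrogenation of the exocyclic alkene would give 11. The pyranone problem is only deferred, because A4 must itself be made by the classical condensation–cyclodehydration sequence. The alkoxide-mediated condensation risks ring opening of the pyranone, and the phenoxide of A5 is a poor electrophile, so protection would be needed. The final hydrogenation must distinguish the styryl C=C from C2=C3. The route would be longer and end with a chemoselectivity problem.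

**Alternative 3:** cut the C2–CH2 bond. A decarboxylative radical conjugate addition (anodic or via a redox-active ester) of the 2-arylethyl radical from 3-(4-hydroxy-3-methoxyphenyl)propanoic acid A8 to C2 of 6,7-dimethoxy-4H-chromen-4-one A7 would give the racemic chromanone A9, which would then be dehydrogenated to 11. The electron-rich guaiacyl ring of A8 is expected to be oxidised at lower potential than the carboxylate, so a direct anodic version is doubtful. The addition creates a C2 stereocentre that must be erased by an oxidation that electron-rich arenes and a free phenol tolerate poorly. A7 still has to be built first, so the sequence gains nothing in length or convergence.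

Key step: step 4

## Steps

Step 1
Reactants: 1 zingerone [4-(4-hydroxy-3-methoxyphenyl)butan-2-one]
Product: 2 4-[3-methoxy-4-(methoxymethoxy)phenyl]butan-2-one
Conditions: MOMCl (1.3 equiv), i-Pr2NEt (2 equiv), CH2Cl2, 0 °C → rt
Reagents that add atoms: chloromethyl methyl ether (MOMCl), COCCl
Why: MOM ether formation (O-alkylation of the phenol by the oxocarbenium-type electrophile); the ketone is inert to the hindered amine base, and the acetal masks the acidic, nucleophilic ArOH for steps 2 and 4.

Step 2
Reactants: 2 4-[3-methoxy-4-(methoxymethoxy)phenyl]butan-2-one
Product: 4 4-(but-3-yn-1-yl)-2-methoxy-1-(methoxymethoxy)benzene, via enol phosphate 3 (not isolated)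
Conditions: LDA (1.1 equiv), THF, −78 °C; ClP(O)(OEt)2 (1.15 equiv), −78 °C → rt; then added to LDA (2.3 equiv), THF, −78 °C → rt; aq. NH4Cl
Reagents that add atoms: diethyl chlorophosphate, CCOP(=O)(Cl)OCC (its atoms are carried only by 3 and leave again on the way to 4)
Why: Negishi one-pot conversion of a methyl ketone into a terminal alkyne: kinetic deprotonation at CH3, O-phosphorylation to the terminal enol phosphate 3, then LDA-induced β-elimination of diethyl phosphate; the product is held as its lithium acetylide until the quench, which should prevent isomerisation to the allene or internal alkyne.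

Step 3
Reactants: 5 3,4-dimethoxyphenol
Product: 6 2-iodo-4,5-dimethoxyphenol
Conditions: NIS (1.0 equiv), MeCN, −20 → 0 °C, dark
Reagents that add atoms: N-iodosuccinimide, O=C1CCC(=O)N1I
Why: Electrophilic aromatic iodination; the position ortho to OH and para to the 3-methoxy group is the most activated and least hindered, whereas the other ortho position lies between two oxygen substituents, so mono-iodination should occur at the carbon that becomes C4a.

Step 4
Reactants: 6 2-iodo-4,5-dimethoxyphenol; 7 carbon monoxide; 4 4-(but-3-yn-1-yl)-2-methoxy-1-(methoxymethoxy)benzene
Product: 10 6,7-dimethoxy-2-{2-[3-methoxy-4-(methoxymethoxy)phenyl]ethyl}-4H-chromen-4-one, via hydroxyaryl ynone 8 (not isolated), via enaminone 9 (not isolated)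
Conditions: PdCl2(dppf) (5 mol %), CO (20 bar), 4 (1.3 equiv), Et2NH, 120 °C, autoclave; aq. citric acid work-up
Reagents that add atoms: diethylamine, CCNCC (its atoms are carried only by 9 and are released again on ring closure)
Why: Pd(0) should insert into the C–I bond of 6, CO should insert to give the aroyl-palladium(II) species (fast for an electron-rich aryl group under CO pressure), and copper-free, amine-assisted alkynylation with 4 followed by reductive elimination should give ynone 8, forming C4a–C4 and C4–C3. Diethylamine then adds to the β-carbon of 8 to give enaminone 9, and the ortho-hydroxyl, held near by hydrogen bonding to the C4 carbonyl, attacks the amine-bearing carbon and expels diethylamine, forming O1–C2 and closing the pyranone. The closest known reaction type is the palladium-catalysed carbonylative Sonogashira coupling–annulation of ortho-iodophenols with terminal alkynes to chromones and flavones, which tolerates alkyl acetylenes. The single ring closes by a 6-endo addition–elimination at C2 of 9, which is the net 6-endo-dig outcome on 8. No stereocentre is formed. The step needs three selectivities: CO insertion before alkynylation (otherwise direct coupling and closure to a 2-substituted benzofuran), capture of the aroyl-palladium by the alkyne and not by amine or phenoxide, and 6-endo over 5-exo closure (otherwise an aurone-type 2-alkylidenebenzofuranone). The first is addressed by CO pressure, the second by an excess of 4 and the bidentate ligand, and the third by the amine relay, which makes C2 the only electrophilic carbon of 9.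

Step 5
Reactants: 10 6,7-dimethoxy-2-{2-[3-methoxy-4-(methoxymethoxy)phenyl]ethyl}-4H-chromen-4-one
Product: 11 2-[2-(4-hydroxy-3-methoxyphenyl)ethyl]-6,7-dimethoxy-4H-chromen-4-one (target)
Conditions: HCl (1.25 M in MeOH), 40 °C
Reagents that add atoms: none
Why: Acid-catalysed acetal exchange (MOM cleavage) via the oxocarbenium ion; the γ-pyranone is only reversibly O-protonated and the aryl methyl ethers are inert to dilute methanolic acid, so only the guaiacyl OH should be released.

## Compound list

1 | zingerone, 4-(4-hydroxy-3-methoxyphenyl)butan-2-one | CC(=O)CCc1ccc(O)c(OC)c1 | starting material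
2 | 4-[3-methoxy-4-(methoxymethoxy)phenyl]butan-2-one | CC(=O)CCc1ccc(OCOC)c(OC)c1 | intermediate
3 | diethyl 4-[3-methoxy-4-(methoxymethoxy)phenyl]but-1-en-2-yl phosphate (enol phosphate, not isolated) | C=C(CCc1ccc(OCOC)c(OC)c1)OP(=O)(OCC)OCC | intermediate
4 | 4-(but-3-yn-1-yl)-2-methoxy-1-(methoxymethoxy)benzene | C#CCCc1ccc(OCOC)c(OC)c1 | intermediate
5 | 3,4-dimethoxyphenol | COc1ccc(O)cc1OC | starting material
6 | 2-iodo-4,5-dimethoxyphenol | COc1cc(O)c(I)cc1OC | intermediate
7 | carbon monoxide | [C-]#[O+] | starting material
8 | 1-(2-hydroxy-4,5-dimethoxyphenyl)-5-[3-methoxy-4-(methoxymethoxy)phenyl]pent-2-yn-1-one (ynone, not isolated) | COCOc1ccc(CCC#CC(=O)c2cc(OC)c(OC)cc2O)cc1OC | intermediate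
9 | (E)-3-(diethylamino)-1-(2-hydroxy-4,5-dimethoxyphenyl)-5-[3-methoxy-4-(methoxymethoxy)phenyl]pent-2-en-1-one (enaminone, not isolated) | CCN(CC)/C(CCc1ccc(OCOC)c(OC)c1)=C/C(=O)c1cc(OC)c(OC)cc1O | intermediate
10 | 6,7-dimethoxy-2-{2-[3-methoxy-4-(methoxymethoxy)phenyl]ethyl}-4H-chromen-4-one | COCOc1ccc(CCc2cc(=O)c3cc(OC)c(OC)cc3o2)cc1OC | intermediate
11 | 2-[2-(4-hydroxy-3-methoxyphenyl)ethyl]-6,7-dimethoxy-4H-chromen-4-one | COc1cc(CCc2cc(=O)c3cc(OC)c(OC)cc3o2)ccc1O | target

## Step count and risks

Total step count: 5. Longest linear sequence: 4 steps (1, 2, 4, 5); step 3 is a one-step branch.

**Step 4 (key step).** The most likely failure is interception of the aroyl-palladium intermediate by diethylamine (amide formation) or by a phenoxide (aryl ester formation) before acetylide transfer, because an alkyl acetylene is less acidic and transfers more slowly than an aryl acetylene. A second failure mode is coupling without CO insertion followed by closure to a benzofuran. The fallback replaces the carbonylation by a stepwise polar assembly in which the future C4 is already bonded to the arene. It sets out from 4 and comes back at 8, which is then taken on to 10. Compound 4 is deprotonated (n-BuLi, THF, −78 °C) and added to the lithium phenoxide (pre-formed with LiHMDS) of commercial 2-hydroxy-4,5-dimethoxybenzaldehyde F1. This should give the racemic propargylic alcohol 1-(2-hydroxy-4,5-dimethoxyphenyl)-5-[3-methoxy-4-(methoxymethoxy)phenyl]pent-2-yn-1-ol F2. Oxidation of this benzylic, propargylic alcohol with MnO2 (CH2Cl2, rt) should give 8, now isolated, and Et2NH in EtOH should close it through 9 to 10.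

**Step 2.** The most likely failure is proton transfer between the kinetic enolate and unreacted ketone during phosphorylation, which would place part of the enol phosphate on the internal side and lead to allene or internal alkyne; incomplete elimination is the second risk. The fallback avoids enolate regiochemistry by cutting the methyl carbon off and adding one carbon back. It sets out from 2 and comes back at 4. Haloform cleavage of 2 (NaOBr, dioxane–water, 0 °C) should give 3-[3-methoxy-4-(methoxymethoxy)phenyl]propanoic acid F3. Reduction (BH3·SMe2, THF) should give 3-[3-methoxy-4-(methoxymethoxy)phenyl]propan-1-ol F4, and Dess–Martin oxidation should give 3-[3-methoxy-4-(methoxymethoxy)phenyl]propanal F5. Ohira–Bestmann homologation (dimethyl (1-diazo-2-oxopropyl)phosphonate, K2CO3, MeOH) should then give 4.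

**Step 3.** The most likely failure is oxidation of the very electron-rich free phenol by the iodonium source (oxidative dearomatisation towards a quinone), or a second iodination at the remaining ortho position. The fallback removes the phenol from the substitution step, so that the ring is iodinated as a less oxidisable aryl ester under control of the methoxy groups. It sets out from 5 and comes back at 6. Acetylation (Ac2O, pyridine) should give 3,4-dimethoxyphenyl acetate F6. Iodination (NIS, cat. TFA, MeCN), directed to the only free position para to a methoxy group, should give 2-iodo-4,5-dimethoxyphenyl acetate F7. Methanolysis (K2CO3, MeOH, rt) should release 6.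

## Further compounds

F1 | step 4 | 2-hydroxy-4,5-dimethoxybenzaldehyde | COc1cc(O)c(C=O)cc1OC
F2 | step 4 | 1-(2-hydroxy-4,5-dimethoxyphenyl)-5-[3-methoxy-4-(methoxymethoxy)phenyl]pent-2-yn-1-ol (racemic) | COCOc1ccc(CCC#CC(O)c2cc(OC)c(OC)cc2O)cc1OC
F3 | step 2 | 3-[3-methoxy-4-(methoxymethoxy)phenyl]propanoic acid | COCOc1ccc(CCC(=O)O)cc1OC
F4 | step 2 | 3-[3-methoxy-4-(methoxymethoxy)phenyl]propan-1-ol | COCOc1ccc(CCCO)cc1OC
F5 | step 2 | 3-[3-methoxy-4-(methoxymethoxy)phenyl]propanal | COCOc1ccc(CCC=O)cc1OC
F6 | step 3 | 3,4-dimethoxyphenyl acetate | COc1ccc(OC(C)=O)cc1OC
F7 | step 3 | 2-iodo-4,5-dimethoxyphenyl acetate | COc1cc(OC(C)=O)c(I)cc1OC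
A1 | alternative 1 | 1-(2-hydroxy-4,5-dimethoxyphenyl)ethan-1-one | CC(=O)c1cc(OC)c(OC)cc1O
A2 | alternative 1 | methyl 3-[3-methoxy-4-(methoxymethoxy)phenyl]propanoate | COCOc1ccc(CCC(=O)OC)cc1OC
A3 | alternative 1 | 1-(2-hydroxy-4,5-dimethoxyphenyl)-5-[3-methoxy-4-(methoxymethoxy)phenyl]pentane-1,3-dione | COCOc1ccc(CCC(=O)CC(=O)c2cc(OC)c(OC)cc2O)cc1OC
A4 | alternative 2 | 6,7-dimethoxy-2-methyl-4H-chromen-4-one | Cc1cc(=O)c2cc(OC)c(OC)cc2o1
A5 | alternative 2 | 4-hydroxy-3-methoxybenzaldehyde | COc1cc(C=O)ccc1O
A6 | alternative 2 | (E)-2-[2-(4-hydroxy-3-methoxyphenyl)ethenyl]-6,7-dimethoxy-4H-chromen-4-one | COc1cc(/C=C/c2cc(=O)c3cc(OC)c(OC)cc3o2)ccc1O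
A7 | alternative 3 | 6,7-dimethoxy-4H-chromen-4-one | O=c1ccoc2cc(OC)c(OC)cc12
A8 | alternative 3 | 3-(4-hydroxy-3-methoxyphenyl)propanoic acid | COc1cc(CCC(=O)O)ccc1O
A9 | alternative 3 | 2-[2-(4-hydroxy-3-methoxyphenyl)ethyl]-6,7-dimethoxychroman-4-one (racemic) | COc1cc(CCC2CC(=O)c3cc(OC)c(OC)cc3O2)ccc1O
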